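**Strategy.** Ring A is cut across its two para-related bonds, C2–C3 and C5–C10. This makes C10–C1–C2 an acetone α,α′-dianion equivalent (C1 as ketone) and C3/C5, insulated by the gem-dimethyl carbon C4, a 1,3-dielectrophile. Because C5–C10 is also the ring-fusion bond, one flask closes ring B and then ring A. The precursor is an acyclic tert-butyl β-keto ester carrying a regiodefined C10=C1 silyl enol ether, a C5=C6–C7 enone and a C3 aldehyde. Sc(OTf)3 triggers an intramolecular Mukaiyama–Michael addition (C5–C10, setting C5 and quaternary C10 from C9); base then closes C2–C3 by aldol condensation.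

Key step: step 8

Remark: labdane numbering (C1–C20; C17 = carboxyl carbon, C20 = methyl on C10) and the α/β convention are used for all intermediates; TBS = tert-butyldimethylsilyl.
Remark: the oxazaborolidinium catalyst of step 4 is defined as the enantiomer that shields the Si face of C9 of enone 6.
Remark: aldehyde 9 is used as its commercial dimer, which dissociates to the monomer on warming.

Step 1
Reactants: 1 (S)-citronellol, (3S)-3,7-dimethyloct-6-en-1-ol
Product: 2 tert-butyl{[(3S)-3,7-dimethyloct-6-en-1-yl]oxy}dimethylsilane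
Conditions: TBSCl, imidazole, DMF, 0 °C to rt
Reagents that add atoms: tert-butyldimethylsilyl chloride, CC(C)(C)[Si](C)(C)Cl
Why: Imidazole-promoted silylation of the primary alcohol protects C15–OH through the later strong-base steps, which an acetate would not survive; the C13 centre comes from the chiral pool and is not touched.

Step 2
Reactants: 2 tert-butyl{[(3S)-3,7-dimethyloct-6-en-1-yl]oxy}dimethylsilane
Product: 4 (4S)-6-[(TBS)oxy]-4-methylhexanal, via ozonide 3 (not isolated)
Conditions: O3, CH2Cl2, −78 °C; then Me2S, −78 °C to rt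
Reagents that add atoms: ozone, [O-][O+]=O
Why: Ozonolysis with reductive work-up cleaves the only alkene and should give the aldehyde whose carbonyl carbon becomes C9.

Step 3
Reactants: 4 (4S)-6-[(TBS)oxy]-4-methylhexanal; 5 3-(triphenyl-λ5-phosphanylidene)butan-2-one
Product: 6 (3E,7S)-9-[(TBS)oxy]-3,7-dimethylnon-3-en-2-one
Conditions: toluene, 90 °C
Reagents that add atoms: none
Why: Wittig olefination with the stabilized α-methyl acyl ylide should give the (E)-trisubstituted enone, which holds C9=C10, the C20 methyl and the C1 ketone with its C2 methyl.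

Step 4
Reactants: 6 (3E,7S)-9-[(TBS)oxy]-3,7-dimethylnon-3-en-2-one; 7 tert-butyl[(1-tert-butoxyethenyl)oxy]dimethylsilane
Product: 8 tert-butyl (3S,6S)-8-[(TBS)oxy]-3-{3-[(TBS)oxy]but-2-en-2-yl}-6-methyloctanoate
Conditions: 1-(2-methylphenyl)-3,3-diphenyltetrahydro-1H,3H-pyrrolo[1,2-c][1,3,2]oxazaborole·HNTf2 (20 mol %, whichever enantiomer leads to (3S,6S)-8), toluene, −78 to −40 °C
Reagents that add atoms: none
Why: In this enantioselective Mukaiyama–Michael addition the chiral oxazaborolidinium ion binds the enone carbonyl and exposes the Re face of C9 to the ketene silyl acetal, which sets C9 (9α-H of the target), and silyl transfer to the new enolate fixes the C10=C1 enol ether regiochemistry that enolization of the ketone could not give.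

Step 5
Reactants: 9 3-hydroxy-2,2-dimethylpropanal; 10 2-(triphenyl-λ5-phosphanylidene)acetaldehyde
Product: 11 (2E)-5-hydroxy-4,4-dimethylpent-2-enal
Conditions: toluene, 80 °C
Reagents that add atoms: none
Why: Wittig olefination with the formyl-stabilized ylide should give the (E)-enal that carries C3 to C7; the free hydroxyl is tolerated and the product cannot cyclize because of its (E)-alkene.

Step 6
Reactants: 8 tert-butyl (3S,6S)-8-[(TBS)oxy]-3-{3-[(TBS)oxy]but-2-en-2-yl}-6-methyloctanoate; 11 (2E)-5-hydroxy-4,4-dimethylpent-2-enal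
Product: 12 tert-butyl (4E)-2-[(1S,4S)-6-[(TBS)oxy]-1-{3-[(TBS)oxy]but-2-en-2-yl}-4-methylhexyl]-3,7-dihydroxy-6,6-dimethylhept-4-enoate
Conditions: LiN(i-Pr)2, THF, −78 °C; then sodium alkoxide of 11 (from NaH, THF, 0 °C), −78 °C; aq. NH4Cl
Reagents that add atoms: none
Why: Aldol addition of the lithium ester enolate (C8) to the enal carbonyl (C7) should occur 1,2 at −78 °C and forms the C7–C8 bond; the silyl enol ether is inert to the amide base, and the new C7 and C8 centres are lost again later.

Step 7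
Reactants: 12 tert-butyl (4E)-2-[(1S,4S)-6-[(TBS)oxy]-1-{3-[(TBS)oxy]but-2-en-2-yl}-4-methylhexyl]-3,7-dihydroxy-6,6-dimethylhept-4-enoate
Product: 13 tert-butyl (4E)-2-[(1S,4S)-6-[(TBS)oxy]-1-{3-[(TBS)oxy]but-2-en-2-yl}-4-methylhexyl]-6,6-dimethyl-3,7-dioxohept-4-enoate
Conditions: (n-Pr4N)RuO4 (10 mol %), N-methylmorpholine N-oxide, 4 Å molecular sieves, CH2Cl2, 0 °C to rt
Reagents that add atoms: none
Why: The neutral Ley–Griffith oxidation should convert the allylic alcohol into the C7 enone carbonyl and the neopentyl alcohol into the C3 aldehyde in one step while sparing the silyl enol ether.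

Step 8
Reactants: 13 tert-butyl (4E)-2-[(1S,4S)-6-[(TBS)oxy]-1-{3-[(TBS)oxy]but-2-en-2-yl}-4-methylhexyl]-6,6-dimethyl-3,7-dioxohept-4-enoate
Product: 16 tert-butyl 15-[(TBS)oxy]-1,7-dioxolabd-2-en-17-oate (5α-H, 9α-H, 10β-CH3, 13S; C8 epimers and enol), via 2,3-seco Michael adduct 14 (not isolated), via dienone silyl enol ether 15 (not isolated)
Conditions: Sc(OTf)3 (10 mol %), 2,6-di-tert-butylpyridine (20 mol %), CH2Cl2 (0.005 M), −40 °C; then KOt-Bu, THF, −40 to 0 °C; aq. NH4Cl, then 10% aq. citric acid, THF, rt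
Reagents that add atoms: none
Why: Sc(OTf)3 binds the β-keto ester in a two-point fashion and so activates the C5=C6–C7=O enone over the monodentate aldehyde; the tetrasubstituted silyl enol ether then adds through C10 to C5 (intramolecular Mukaiyama–Michael addition, 6-(enolexo)-endo-trig, closing ring B), and the silyl group moves to the C7 enolate oxygen, which masks C7 against aldol attack. KOt-Bu then enolizes the liberated C1 methyl ketone, which is possible only at C2 because C10 is now quaternary, and the C2 enolate condenses with the C3 aldehyde (6-(enolendo)-exo-trig aldol closing ring A, then E1cB loss of water); the closest known reaction types are Lewis-acid Mukaiyama–Michael cyclizations and the aldol half of a Robinson annulation. C5 and C10 are set in the first closure under kinetic control by C9: a chair transition state with the C9 side chain and the C5 substituent equatorial, and with C9–H eclipsing the enol ether to avoid allylic 1,3-strain, places the C1 acyl arm equatorial and the C10 methyl axial, anti to C5–H, which is the trans ring fusion with the methyl cis to the side chain. The step needs C10 and not C2 to be the first nucleophile and C5 and not C7 or C3 the first electrophile; the preformed C10=C1 silyl enol ether secures the first, ring size (six against four or eight) and chelate activation secure the second, and high dilution should suppress intermolecular aldol addition. Because the Michael adduct is held as a silyl enol ether, the ring fusion should not equilibrate by retro-Michael reaction.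

Step 9
Reactants: 16 tert-butyl 15-[(TBS)oxy]-1,7-dioxolabd-2-en-17-oate
Product: 17 tert-butyl 15-[(TBS)oxy]-1,7-dioxolabdan-17-oate (C8 epimers and enol)
Conditions: H2 (1 atm), 10% Pd/C, EtOAc, rt
Reagents that add atoms: none
Why: Catalytic hydrogenation should saturate the cis-disubstituted enone bond C2=C3 and leave both carbonyl groups and the enolized β-keto ester untouched.

Step 10
Reactants: 17 tert-butyl 15-[(TBS)oxy]-1,7-dioxolabdan-17-oate
Product: 18 tert-butyl 15-[(TBS)oxy]-1,7-bis[(trifluoromethanesulfonyl)oxy]labda-1,7-dien-17-oate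
Conditions: KN(SiMe3)2 (2.3 equiv), THF, −78 °C; then PhNTf2, −78 to 0 °C
Reagents that add atoms: N-phenylbis(trifluoromethanesulfonimide), O=S(=O)(N(c1ccccc1)S(=O)(=O)C(F)(F)F)C(F)(F)F
Why: The base deprotonates first the β-keto ester and then the C1 ketone at C2, its only enolizable position, and O-triflation of both enolates gives the C7=C8 and C1=C2 enol triflates.

Step 11
Reactants: 18 tert-butyl 15-[(TBS)oxy]-1,7-bis[(trifluoromethanesulfonyl)oxy]labda-1,7-dien-17-oate
Product: 19 tert-butyl 15-[(TBS)oxy]labda-1,7-dien-17-oate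
Conditions: Pd(OAc)2 (10 mol %), PPh3, HCO2H, n-Bu3N, DMF, 60 °C
Reagents that add atoms: none
Why: Palladium-catalysed formate reduction of enol triflates (oxidative addition, hydride transfer from formate, reductive elimination) should replace both triflate groups by hydrogen, giving the C7=C8 unsaturated ester of the target and removing the C1 oxygen.

Step 12
Reactants: 19 tert-butyl 15-[(TBS)oxy]labda-1,7-dien-17-oate
Product: 20 tert-butyl 15-[(TBS)oxy]labd-7-en-17-oate
Conditions: RhCl(PPh3)3 (10 mol %), H2 (1 atm), benzene/EtOH, rt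
Reagents that add atoms: none
Why: Homogeneous hydrogenation with this rhodium complex should reduce the cis-disubstituted, unconjugated C1=C2 bond and leave the trisubstituted, ester-conjugated and hindered C7=C8 bond.

Step 13
Reactants: 20 tert-butyl 15-[(TBS)oxy]labd-7-en-17-oate
Product: 22 (5S,9R,10S,13S)-15-acetoxylabd-7-en-17-oic acid, via hydroxy acid 21 (not isolated)
Conditions: CF3CO2H, CH2Cl2, H2O, 0 °C to rt; evaporate; then Ac2O, pyridine, rt; H2O
Reagents that add atoms: acetic anhydride, CC(=O)OC(C)=O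
Why: Acidolysis should cleave the tert-butyl ester and the primary silyl ether together, and acetylation then esterifies the primary alcohol while the mixed anhydride formed at the carboxyl group is hydrolysed on aqueous work-up.

Compound list
1 | (S)-citronellol, (3S)-3,7-dimethyloct-6-en-1-ol | OCC[C@@H](C)CCC=C(C)C | starting material
2 | tert-butyl{[(3S)-3,7-dimethyloct-6-en-1-yl]oxy}dimethylsilane | CC(C)(C)[Si](C)(C)OCC[C@@H](C)CCC=C(C)C | intermediate
3 | ozonide of 2, 3-{(3S)-5-[(TBS)oxy]-3-methylpentyl}-5,5-dimethyl-1,2,4-trioxolane | CC(C)(C)[Si](C)(C)OCC[C@@H](C)CCC1OOC(C)(C)O1 | intermediate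
4 | (4S)-6-[(TBS)oxy]-4-methylhexanal | CC(C)(C)[Si](C)(C)OCC[C@@H](C)CCC=O | intermediate
5 | 3-(triphenyl-λ5-phosphanylidene)butan-2-one | CC(=O)C(C)=P(c1ccccc1)(c1ccccc1)c1ccccc1 | starting material
6 | (3E,7S)-9-[(TBS)oxy]-3,7-dimethylnon-3-en-2-one | CC(C)(C)[Si](C)(C)OCC[C@@H](C)CC/C=C(\C)C(C)=O | intermediate
7 | tert-butyl[(1-tert-butoxyethenyl)oxy]dimethylsilane | C=C(OC(C)(C)C)O[Si](C)(C)C(C)(C)C | starting material
8 | tert-butyl (3S,6S)-8-[(TBS)oxy]-3-{3-[(TBS)oxy]but-2-en-2-yl}-6-methyloctanoate (enol ether geometry not defined) | CC(C)(C)[Si](C)(C)OCC[C@@H](C)CC[C@H](C(C)=C(C)O[Si](C)(C)C(C)(C)C)CC(=O)OC(C)(C)C | intermediate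
9 | 3-hydroxy-2,2-dimethylpropanal | CC(C)(CO)C=O | starting material
10 | 2-(triphenyl-λ5-phosphanylidene)acetaldehyde | O=CC=P(c1ccccc1)(c1ccccc1)c1ccccc1 | starting material
11 | (2E)-5-hydroxy-4,4-dimethylpent-2-enal | OCC(C)(C)/C=C/C=O | intermediate
12 | tert-butyl (4E)-2-[(1S,4S)-6-[(TBS)oxy]-1-{3-[(TBS)oxy]but-2-en-2-yl}-4-methylhexyl]-3,7-dihydroxy-6,6-dimethylhept-4-enoate (epimers at C7 and C8) | CC(C)(C)[Si](C)(C)OCC[C@@H](C)CC[C@H](C(C)=C(C)O[Si](C)(C)C(C)(C)C)C(C(=O)OC(C)(C)C)C(O)/C=C/C(C)(C)CO | intermediate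
13 | tert-butyl (4E)-2-[(1S,4S)-6-[(TBS)oxy]-1-{3-[(TBS)oxy]but-2-en-2-yl}-4-methylhexyl]-6,6-dimethyl-3,7-dioxohept-4-enoate (epimers at C8) | CC(C)(C)[Si](C)(C)OCC[C@@H](C)CC[C@H](C(C)=C(C)O[Si](C)(C)C(C)(C)C)C(C(=O)OC(C)(C)C)C(=O)/C=C/C(C)(C)C=O | intermediate
14 | tert-butyl 7,15-bis[(TBS)oxy]-1,3-dioxo-2,3-secolabd-6-en-17-oate (5α-H, 9α-H, 10β-CH3, 13S) | CC(C)(C)[Si](C)(C)OCC[C@@H](C)CC[C@H]1C(C(=O)OC(C)(C)C)C(O[Si](C)(C)C(C)(C)C)=C[C@@H](C(C)(C)C=O)[C@]1(C)C(C)=O | intermediate
15 | tert-butyl 7,15-bis[(TBS)oxy]-1-oxolabda-2,6-dien-17-oate (5α-H, 9α-H, 10β-CH3, 13S) | CC(C)(C)[Si](C)(C)OCC[C@@H](C)CC[C@H]1C(C(=O)OC(C)(C)C)C(O[Si](C)(C)C(C)(C)C)=C[C@H]2C(C)(C)C=CC(=O)[C@]12C | intermediate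
16 | tert-butyl 15-[(TBS)oxy]-1,7-dioxolabd-2-en-17-oate (5α-H, 9α-H, 10β-CH3, 13S) | CC(C)(C)[Si](C)(C)OCC[C@@H](C)CC[C@H]1C(C(=O)OC(C)(C)C)C(=O)C[C@H]2C(C)(C)C=CC(=O)[C@]12C | intermediate
17 | tert-butyl 15-[(TBS)oxy]-1,7-dioxolabdan-17-oate (5α-H, 9α-H, 10β-CH3, 13S) | CC(C)(C)[Si](C)(C)OCC[C@@H](C)CC[C@H]1C(C(=O)OC(C)(C)C)C(=O)C[C@H]2C(C)(C)CCC(=O)[C@]12C | intermediate
18 | tert-butyl 15-[(TBS)oxy]-1,7-bis[(trifluoromethanesulfonyl)oxy]labda-1,7-dien-17-oate | CC(C)(C)[Si](C)(C)OCC[C@@H](C)CC[C@H]1C(C(=O)OC(C)(C)C)=C(OS(=O)(=O)C(F)(F)F)C[C@H]2C(C)(C)CC=C(OS(=O)(=O)C(F)(F)F)[C@]12C | intermediate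
19 | tert-butyl 15-[(TBS)oxy]labda-1,7-dien-17-oate | CC(C)(C)[Si](C)(C)OCC[C@@H](C)CC[C@H]1C(C(=O)OC(C)(C)C)=CC[C@H]2C(C)(C)CC=C[C@]12C | intermediate
20 | tert-butyl 15-[(TBS)oxy]labd-7-en-17-oate | CC(C)(C)[Si](C)(C)OCC[C@@H](C)CC[C@H]1C(C(=O)OC(C)(C)C)=CC[C@H]2C(C)(C)CCC[C@]12C | intermediate
21 | 15-hydroxylabd-7-en-17-oic acid | OCC[C@@H](C)CC[C@H]1C(C(=O)O)=CC[C@H]2C(C)(C)CCC[C@]12C | intermediate
22 | (5S,9R,10S,13S)-15-acetoxylabd-7-en-17-oic acid | CC(=O)OCC[C@@H](C)CC[C@H]1C(C(=O)O)=CC[C@H]2C(C)(C)CCC[C@]12C | target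

Total step count: 13. Longest linear sequence: 12 steps (steps 1–4 and 6–13; step 5 makes the second fragment).

Steps most likely to fail

Step 8. The silyl enol ether may add to the aldehyde of a second molecule during the Lewis acid stage, or the first closure may stall, so that oligomers form instead of ring B. The fallback sets out from diol 12 and keeps the aldehyde masked until ring B is closed, at the price of closing the two rings in separate flasks. MnO2 (CH2Cl2, rt) oxidizes only the allylic alcohol to give the keto alcohol F1. Sc(OTf)3 under the conditions of step 8 then closes ring B to give the ring-B silyl enol ether alcohol F2. Oxidation with (n-Pr4N)RuO4 and N-methylmorpholine N-oxide gives the aldehyde 14, now isolated, and KOt-Bu followed by citric acid returns the route to 16.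

Step 4. Facial selectivity at C9 may be poor with this α-branched acyclic enone, or the ketene acetal may add to the carbonyl group instead of the β-carbon. The fallback sets out from enone 6 and uses a covalently bound sulfur auxiliary. The lithium enolate of tert-butyl (R)-(p-tolylsulfinyl)acetate is added in conjugate fashion at −78 °C and the resulting ketone enolate is trapped with TBSCl, which gives the α-sulfinyl ester silyl enol ether F3 with the same enol ether regiochemistry. Reductive cleavage of the carbon–sulfur bond with aluminium amalgam (Al/Hg, aqueous THF) returns the route to 8.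

Step 12. The hindered C1=C2 bond next to the quaternary C10 may be reduced too slowly, so that the conjugated C7=C8 bond migrates or is reduced as well. The fallback sets out from 17 and never forms the C1=C2 bond. NaH and PhNTf2 triflate only the β-keto ester to give the mono-enol triflate F4, and the palladium–formate reduction of step 11 gives the keto ester F5 with the C7=C8 bond in place. The C1 ketone is then removed by Wolff–Kishner reduction through the N-silyl hydrazone F6 (1,2-bis(tert-butyldimethylsilyl)hydrazine, Sc(OTf)3 cat.; then KOt-Bu, DMSO), which comes back to the route at 20.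

Further compounds
F1 | step 8 | tert-butyl (4E)-2-[(1S,4S)-6-[(TBS)oxy]-1-{3-[(TBS)oxy]but-2-en-2-yl}-4-methylhexyl]-7-hydroxy-6,6-dimethyl-3-oxohept-4-enoate | CC(C)(C)[Si](C)(C)OCC[C@@H](C)CC[C@H](C(C)=C(C)O[Si](C)(C)C(C)(C)C)C(C(=O)OC(C)(C)C)C(=O)/C=C/C(C)(C)CO
F2 | step 8 | tert-butyl 7,15-bis[(TBS)oxy]-3-hydroxy-1-oxo-2,3-secolabd-6-en-17-oate (5α-H, 9α-H, 10β-CH3, 13S) | CC(C)(C)[Si](C)(C)OCC[C@@H](C)CC[C@H]1C(C(=O)OC(C)(C)C)C(O[Si](C)(C)C(C)(C)C)=C[C@@H](C(C)(C)CO)[C@]1(C)C(C)=O
F3 | step 4 | tert-butyl (3R,6S)-8-[(TBS)oxy]-3-{3-[(TBS)oxy]but-2-en-2-yl}-6-methyl-2-[(R)-4-methylbenzenesulfinyl]octanoate | CC(C)(C)[Si](C)(C)OCC[C@@H](C)CC[C@H](C(C)=C(C)O[Si](C)(C)C(C)(C)C)C(C(=O)OC(C)(C)C)[S@@](=O)c1ccc(C)cc1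
F4 | step 12 | tert-butyl 15-[(TBS)oxy]-1-oxo-7-[(trifluoromethanesulfonyl)oxy]labd-7-en-17-oate | CC(C)(C)[Si](C)(C)OCC[C@@H](C)CC[C@H]1C(C(=O)OC(C)(C)C)=C(OS(=O)(=O)C(F)(F)F)C[C@H]2C(C)(C)CCC(=O)[C@]12C
F5 | step 12 | tert-butyl 15-[(TBS)oxy]-1-oxolabd-7-en-17-oate | CC(C)(C)[Si](C)(C)OCC[C@@H](C)CC[C@H]1C(C(=O)OC(C)(C)C)=CC[C@H]2C(C)(C)CCC(=O)[C@]12C
F6 | step 12 | N-(tert-butyldimethylsilyl)hydrazone of F5 at C1 | CC(C)(C)[Si](C)(C)OCC[C@@H](C)CC[C@H]1C(C(=O)OC(C)(C)C)=CC[C@H]2C(C)(C)CCC(=NN[Si](C)(C)C(C)(C)C)[C@]12C
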